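The numbers of this flask are invented; the result is computed.

We start with the easy step of writing down what goes in and what is wanted.

in all of them: starting material 0.10 M; time 6.0 h

|  | temperature |
|---|---|
| elm | 20 °C |
| larch | 45 °C |

    starting material + starting material ⇌ target (K1 = 240 M⁻¹, k1 = 3.2 M⁻¹ h⁻¹, Ea1 = 64.0 kJ mol⁻¹, ΔH1 = −29.0 kJ mol⁻¹)
    starting material + target → side product (k2 = 2.9 M⁻¹ h⁻¹, Ea2 = 64.0 kJ mol⁻¹)
    (constants at 20 °C)

- a species is counted by the starting material in it: one target counts as two
- a species is counted by the starting material in it: one side product counts as three
- for a step with 2 of a species take k times the square, and two of it per event
- the list of constants is for 20 °C, to be carried to other temperatures by the activation energies and enthalpies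

- which of these there is most of at the end, counted by the starting material in it, elm (target / side product / starting material)
- which of these there is most of at the end, counted by the starting material in it, larch (target / side product / starting material)
- the largest of these amounts at the end, in percent of the starting material charged, elm
- the largest of these amounts at the end, in percent of the starting material charged, larch

The rule of thumb at the bench says that a large equilibrium constant sends the charge to target. To test this we count in fractions of the charge and treat the first step as a pre-equilibrium, always in balance. Carried to 45 °C for larch, its constant falls to 94.2 M⁻¹, while both rate constants rise 7.87-fold. In balance, the target share equals the free share of starting material squared, times 2 times the constant times the charged concentration. That multiplier is 48.0 in elm and 18.8 in larch, and we call it the hold number. With the two shares summing to the charge, as they do before any side product has formed, the balance gives elm 13.4 % free and 86.6 % as target, and it gives larch 20.5 % free.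

The border is the time the first step needs to return to balance: one over 4 times its rate constant times the free concentration, plus its back constant, taken at the free share just found. Elm needs 5.40 h, about as long as the run, so the rule stops there and we give elm no figure of our own. Larch needs 0.428 h, far shorter than the run, so we go on with larch.

Each loss event takes 3 units of the charge out of the free and target shares. Following this in larch with the first step in balance, the drain count, 0.5 over the free share squared plus 2 times the hold number over the free share, rises steadily by 64.5 h⁻¹. Taking the balance as reached at the start, we begin it at 195, and it reaches 583 at 6.0 h. For larch this means free 7.60 %, target 10.9 % and side product 81.5 %.

The forecast, saying of larch “Dimerisation equilibrates within about 1 h”, put target first in elm at 46 % and side product first in larch at 81 %.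

Elm gives target first at 46.0 %, and there target over free squared reads 14.6 against a hold number of 48.0. Larch gives side product first at 81.7 %, with 7.22 % free and 11.0 % target, and the same reading is 21.1 against 18.8. The neighbour is larch read at 2.5 h. There the count reaches 357, which gives free 11.8 %, target 26.1 % and side product 62.1 %. That flask holds 10.4 % free, 25.5 % target and 64.1 % side product.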